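## Structural features

Diffractaic acid (13) is a para-depside: two benzene rings, each with five substituents and one hydrogen, are joined only by an aryl ester whose carbonyl sits on ring A C1 and whose oxygen sits on ring B C4. Ring A is a 2,4-dimethoxy-3,6-dimethylbenzoyl unit, so the ester carbonyl is flanked by the C2 methoxy and the C6 methyl group and is shielded on the acyl side. Ring B is a 2-hydroxy-3,6-dimethylbenzoic acid: the C2–OH lies ortho to the C1 carboxyl, C3 and C6 carry methyl groups, and C5 is the only ring CH. There is no stereocentre and no further ring or chain, so no stereochemical relationship has to be set. The fragile points are the depside ester (alcoholysis, hydrolysis and acyl transfer under basic nucleophilic conditions), the ring B hydroxy acid (loss of CO2 on heating in acid, because an oxygen stands para to the carboxyl) and both electron-rich rings (electrophilic halogenation, oxidation). The real difficulty is regiochemical: the two oxygens of the resorcinol core of ring B must be told apart, the carboxyl must stand ortho to the free one, and a hindered ester must be made without protecting-group traffic. The key step exploits the fact that ring B without its carboxyl is the monoester of symmetric 2,5-dimethylresorcinol, whose free C2–OH has a single open ortho carbon, C1, because C3 is methylated; the same diol also carries the oxygenation and methylation pattern of ring A.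

## Logic of the disconnections

13 ⇒ 9 + 10. The ring B C1–C(carboxyl) bond is cut. The carboxyl is the only ring B substituent that 1 lacks, and removing it leaves a phenol whose only open ortho position is the one to be functionalised. The gain is a precursor that needs no protecting group and a route in which the decarboxylation-prone hydroxy acid appears only at the very end. The forward step must carboxylate ortho (C1) and not para (C5) to the free hydroxyl, on a ring activated by only one free phenol, and must leave the depside ester intact. Compound 9 is deliberately left unprotected: its free C2–OH is the directing group, and any mask would cost steps before and after. The step passes through 11 and 12.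

9 ⇒ 7 (activated as 8) + 1. The ester C(acyl)–O(ring B C4) bond is cut. This is the natural retron of a depside and divides the molecule into two monocyclic pieces that both trace back to 1. The forward step must acylate only one of the two equivalent hydroxyls of 1 and must force a nucleophile onto a carbonyl shielded on both sides. An excess of 1 and nucleophilic catalysis on the reactive derivative 8 answer both demands.

7 ⇒ 6 ⇒ 3 + 4. First the oxidation level is adjusted (acid back to aldehyde, no skeletal cut), then the ring A C1–C(formyl) bond is cut. The two open positions of 3 are equivalent by symmetry and doubly activated, so electrophilic one-carbon substitution has no regiochemical question. The forward steps must stop at mono-substitution (via 5) and must oxidise the aldehyde without halogenating the electron-rich ring.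

3 ⇒ 1 + 2. The two O–CH3 bonds are cut. This returns ring A to 1, which also supplies ring B, so one commercial arene feeds both halves. The forward step must alkylate exhaustively on oxygen and not on carbon.

## Other disconnections considered

Alternative 1: The cut is the ring A C1–C6 bond, which unravels ring A into an open tricarbonyl chain hanging on the depside ester. In the forward key step, the aryl triketo ester benzyl 2-(benzyloxy)-3,6-dimethyl-4-[(4-methyl-3,5,7-trioxooctanoyl)oxy]benzoate A2 would be treated with mild base. The C2 methylene of A2 would add to its C7 ketone, and dehydration with enolisation would give benzyl 2-(benzyloxy)-4-[(2,4-dihydroxy-3,6-dimethylbenzoyl)oxy]-3,6-dimethylbenzoate A1.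
- In favour: the aldol closure places every ring A substituent of A1 from the chain. The ester of A2 is formed from an unhindered aliphatic acyl group, which is better than the hindered acylation of the chosen plan. Ring B arrives with its carboxyl in place, so no late carboxylation of a weakly activated ring is needed, which is also better.
- Against: A2 is an activated aryl ester of a poly-β-carbonyl acid. Claisen-type C-acylation or lactonisation to a pyrone would compete with the aldol mode, and both expel the ring B phenol benzyl 2-(benzyloxy)-4-hydroxy-3,6-dimethylbenzoate A3 and destroy the depside link. A2 would need polyanion chemistry to assemble. A1 then needs methylation of two ring A phenols, one hydrogen-bonded to the ester carbonyl and both on a base-labile depside, and removal of two benzyl groups.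
- Comparison: on structure it builds one ring and one C–C bond, where the chosen plan takes both rings ready-made. On mechanism its regiochemistry is the equal of the chosen plan, but its chemoselectivity among cyclisation modes is less secure than chelation-directed substitution. On step economy it would probably need about twice as many steps, including at least three after A1 against none after the key step of the chosen plan.

Alternative 2: The cut is the ring B C4–O bond, the aryl–oxygen side of the ester. In the forward key step, potassium 2,4-dimethoxy-3,6-dimethylbenzoate A6 would be heated with [3-(benzyloxy)-4-(benzyloxycarbonyl)-2,5-dimethylphenyl](2,4,6-trimethoxyphenyl)iodonium tosylate A5. The carboxylate of A6 would exchange onto the trivalent iodine of A5, and ligand coupling would release the dummy aryl iodide and give benzyl 2-(benzyloxy)-4-[(2,4-dimethoxy-3,6-dimethylbenzoyl)oxy]-3,6-dimethylbenzoate A4.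
- In favour: the hindered acid acts as the nucleophile in the form of A6, so the shielding of its carbonyl no longer matters and there is no mono- versus bis-acylation statistics. On the ester-forming event this is better than the chosen plan. The carboxyl of ring B is again present from the start, also better, and no transition metal is needed.
- Against: A5 needs iodine at ring B C4, a position meta to the directing C2 oxygen, so direct iodination would go to C5 instead. The iodine would have to be derived from the C4 oxygen of A3, which could simply have been acylated. Two ortho-substituted partners must couple at iodine, a stoichiometric aryl iodide is wasted, and A4 still needs hydrogenolysis of two benzyl groups.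
- Comparison: on structure it makes the same bond array from the other side with no gain in simplification. On mechanism, ligand coupling of A6 at iodine is cleaner than addition–elimination at a hindered carbonyl. On step economy it is clearly longer, because the ring B partner A5 needs carboxylation, double protection, installation of iodine and oxidation to the iodonium salt.

Alternative 3: The cut is the ring B C1–C2 and C5–C6 bonds. In the forward key step, the diene 3-methyl-4,4-bis[(trimethylsilyl)oxy]buta-1,3-dien-2-yl 2,4-dimethoxy-3,6-dimethylbenzoate A8 would undergo [4+2] cycloaddition with benzyl but-2-ynoate A9. Loss of one silyloxy group as its silanol from the cyclohexadiene adduct, with desilylation on work-up, would aromatise it to benzyl 4-[(2,4-dimethoxy-3,6-dimethylbenzoyl)oxy]-2-hydroxy-3,6-dimethylbenzoate A7.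
- In favour: one operation builds ring B of A7 with the carboxyl, the free C2–OH and the acylated C4 oxygen already differentiated. There is no statistical mono-acylation and no late carboxylation, which is better than the chosen plan on both counts. The polarity match (CH2 terminus of A8 to the β-carbon of A9) should give the right regiochemistry. A7 then needs only one hydrogenolysis, nearly the equal of the chosen plan after the key step.
- Against: A8 is a moisture-sensitive ketene bis(silyl) acetal that also carries an enol ester. Making it requires a strong amide base next to that ester, so acyl transfer to carbon is the expected side reaction. Its fully substituted terminus disfavours the s-cis conformation, and A9 is a β-substituted, only moderately reactive dienophile, so heating of a labile diene would be needed.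
- Comparison: on structure it forms a ring and two C–C bonds in the key step against one C–C bond. On mechanism it is a pericyclic construction with inherent regiocontrol, set against chelation-controlled aromatic substitution. On step economy the several-step synthesis of A8 plus the deprotection of A7 makes it longer than five steps and far more demanding in handling.

Key step: step 5

Assumption (remark on the chemistry): ring positions are numbered as in the target (ring A C1 bears the ester carbonyl; ring B C1 bears the carboxyl, C2 the free OH, C4 the ester oxygen). The precursor 9 and the product 13 of the key step differ by exactly CO2.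

## Route

Step 1
Reactants: 1 2,5-dimethylresorcinol (2,5-dimethylbenzene-1,3-diol); 2 iodomethane
Product: 3 1,3-dimethoxy-2,5-dimethylbenzene
Conditions: MeI (3 equiv), K2CO3, acetone, reflux
Reagents that add atoms: iodomethane, CI
Why: Double Williamson ether synthesis: K2CO3 generates the phenoxides, which displace iodide from 2 (SN2); excess reagent drives the second, more hindered O-methylation, and carbonate in acetone favours O- over C-alkylation.

Step 2
Reactants: 3 1,3-dimethoxy-2,5-dimethylbenzene; 4 N,N-dimethylformamide
Product: 6 2,4-dimethoxy-3,6-dimethylbenzaldehyde, via aryl iminium chloride 5 (not isolated)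
Conditions: POCl3, DMF, 0 → 80 °C; then H2O, NaOAc, rt
Reagents that add atoms: N,N-dimethylformamide, CN(C)C=O; water, O
Why: Vilsmeier–Haack formylation: the chloroiminium ion from 4 and POCl3 attacks the doubly activated ring of 3, whose two open positions are equivalent by symmetry (each ortho to one methoxy and para to the other), so only one iminium salt 5 can form; the iminium group deactivates the ring against a second substitution, and aqueous acetate hydrolyses 5 to 6.

Step 3
Reactants: 6 2,4-dimethoxy-3,6-dimethylbenzaldehyde
Product: 7 2,4-dimethoxy-3,6-dimethylbenzoic acid
Conditions: NaClO2, NaH2PO4, 2-methylbut-2-ene (excess), t-BuOH/H2O, rt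
Reagents that add atoms: sodium chlorite, [Na+].[O-]Cl=O
Why: Pinnick (Lindgren) oxidation: chlorous acid adds to the aldehyde and fragments to the acid and HOCl, which the alkene scavenger traps before it can chlorinate the electron-rich ring; the buffered medium leaves the methyl ethers untouched and tolerates the hindered aldehyde.

Step 4
Reactants: 7 2,4-dimethoxy-3,6-dimethylbenzoic acid; 1 2,5-dimethylresorcinol (3 equiv)
Product: 9 3-hydroxy-2,5-dimethylphenyl 2,4-dimethoxy-3,6-dimethylbenzoate, via acid chloride 8 (not isolated)
Conditions: (COCl)2, cat. DMF, CH2Cl2, 0 °C → rt, concentrate; then 1 (3 equiv), Et3N, cat. DMAP, THF, N2, 0 °C → rt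
Reagents that add atoms: none
Why: Acyl chloride formation (oxalyl chloride with DMF catalysis) followed by DMAP-catalysed O-acylation of a phenol; the acylpyridinium overcomes the shielding of the carbonyl by the flanking methoxy and methyl groups, and a threefold excess of symmetric 1 (both hydroxyls equivalent, so only one monoester exists) suppresses the bis-ester; unreacted 1 is washed out with water and can be recycled, which also keeps it out of the next step, where it would be carboxylated faster than 9.

Step 5
Reactants: 9 3-hydroxy-2,5-dimethylphenyl 2,4-dimethoxy-3,6-dimethylbenzoate; 10 methoxymagnesium methyl carbonate (CH3OMgOCO2CH3)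
Product: 13 diffractaic acid, via aryloxymagnesium methyl carbonate 11 (not isolated), via magnesium salicylate chelate 12 (not isolated)
Conditions: CH3OMgOCO2CH3 (2 M in DMF, excess), 120 °C, N2 sweep; then cold 1 M HCl, 0 °C
Reagents that add atoms: methoxymagnesium methyl carbonate, COC(=O)O[Mg]OC
Why: Exchange of the phenol of 9 onto magnesium gives 11, which holds the methyl carbonate ligand, a masked CO2, next to the phenoxide oxygen. The carboxyl carbon is then passed to the adjacent ring carbon through a six-membered magnesium-bridged transition state, the ring rearomatises by proton loss, and loss of methanol gives the chelate 12, whose stability pulls the otherwise reversible carboxylation forward; cold acid releases 13. The closest known reaction type is the carboxylation of resorcinols and their mono-O-substituted derivatives with CH3OMgOCO2CH3 in DMF, a mild Kolbe–Schmitt variant. No ring of the product is closed (the chelate ring of 12 is a transient metallacycle) and no stereocentre is formed. The step needs ortho (ring B C1) over para (C5) selectivity: the electrophile is bound to the phenoxide oxygen and cannot reach C5, and the second ortho carbon C3 carries a methyl group. It also needs C–H carboxylation to outrun cleavage of the depside ester: the ester carbonyl is shielded by the C2 methoxy and C6 methyl groups of ring A, the reagent is only weakly nucleophilic, and methanol is swept out as it forms. Ring A has no free phenol, so it cannot bind magnesium and is not carboxylated.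

## Compound list

1 | 2,5-dimethylresorcinol (2,5-dimethylbenzene-1,3-diol) | Cc1cc(O)c(C)c(O)c1 | starting material
2 | iodomethane | CI | starting material
3 | 1,3-dimethoxy-2,5-dimethylbenzene | COc1cc(C)cc(OC)c1C | intermediate
4 | N,N-dimethylformamide | CN(C)C=O | starting material
5 | N-[(2,4-dimethoxy-3,6-dimethylphenyl)methylidene]-N-methylmethanaminium chloride | COc1cc(C)c(C=[N+](C)C)c(OC)c1C.[Cl-] | intermediate
6 | 2,4-dimethoxy-3,6-dimethylbenzaldehyde | COc1cc(C)c(C=O)c(OC)c1C | intermediate
7 | 2,4-dimethoxy-3,6-dimethylbenzoic acid | COc1cc(C)c(C(=O)O)c(OC)c1C | intermediate
8 | 2,4-dimethoxy-3,6-dimethylbenzoyl chloride | COc1cc(C)c(C(Cl)=O)c(OC)c1C | intermediate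
9 | 3-hydroxy-2,5-dimethylphenyl 2,4-dimethoxy-3,6-dimethylbenzoate | COc1cc(C)c(C(=O)Oc2cc(C)cc(O)c2C)c(OC)c1C | intermediate
10 | methoxymagnesium methyl carbonate (magnesium methyl carbonate, CH3OMgOCO2CH3) | COC(=O)O[Mg]OC | starting material
11 | aryloxymagnesium methyl carbonate derived from 9 | COc1cc(C)c(C(=O)Oc2cc(C)cc(O[Mg]OC(=O)OC)c2C)c(OC)c1C | intermediate
12 | magnesium phenoxide–carboxylate chelate of diffractaic acid | COc1cc(C)c(C(=O)Oc2cc(C)c3c(O[Mg]OC3=O)c2C)c(OC)c1C | intermediate
13 | diffractaic acid, 4-[(2,4-dimethoxy-3,6-dimethylbenzoyl)oxy]-2-hydroxy-3,6-dimethylbenzoic acid | COc1cc(C)c(C(=O)Oc2cc(C)c(C(=O)O)c(O)c2C)c(OC)c1C | target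

## Step count and risk assessment

Total step count: 5. Longest linear sequence: 5 steps (1 → 3 → 6 → 7 → 9 → 13; compound 1 enters a second time in step 4).

Least certain steps:

Step 5 (key step). The ring is activated by one free phenoxide only, since the para oxygen is acylated and donates weakly, so carboxylation may be slow. Prolonged heating would then allow transesterification of the depside ester by methoxide or methanol from the reagent, and the product may lose CO2 again if the acidic work-up is warm. Fallback, from 9 and returning at 13: the same carbon is installed at the aldehyde oxidation level by magnesium-directed ortho-formylation (MgCl2, Et3N, paraformaldehyde, MeCN, reflux). This uses the same phenoxide-on-magnesium ortho direction but a far more reactive electrophile, no added alkoxide and a lower temperature, and should give 4-formyl-3-hydroxy-2,5-dimethylphenyl 2,4-dimethoxy-3,6-dimethylbenzoate F1. Chlorite oxidation (NaClO2, sulfamic acid, aqueous dioxane, rt) then converts the aldehyde into the acid 13.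

Step 4. Statistical over-acylation to the bis-ester and slow attack at the shielded carbonyl are the likely problems. Slow attack leaves time for hydrolysis of 8 and for air oxidation of the electron-rich diol under base. Fallback, from 1 and returning at 9: the diol is desymmetrised first by monobenzylation (BnBr, 1 equiv, K2CO3, acetone) to 3-(benzyloxy)-2,5-dimethylphenol F2, purified on cheap material. It is then acylated with 8 (pyridine, cat. DMAP, 60 °C), under forcing conditions if needed because only one hydroxyl is present, to 3-(benzyloxy)-2,5-dimethylphenyl 2,4-dimethoxy-3,6-dimethylbenzoate F3. Hydrogenolysis (H2, Pd/C, EtOAc) then frees the phenol of 9.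

Step 2. Substitution at a position flanked by a methoxy and a methyl group may be slow, and forcing it invites cleavage of an ortho methyl ether by the acidic phosphorus chloride medium. Fallback, from 1 and returning at 6: the order of events is inverted. The far more reactive free diol is formylated (POCl3, DMF, MeCN, 0 °C → rt; then H2O) through N-[(2,4-dihydroxy-3,6-dimethylphenyl)methylidene]-N-methylmethanaminium chloride F4 to 2,4-dihydroxy-3,6-dimethylbenzaldehyde F5. Both phenols are then methylated (MeI, K2CO3, DMF, 50 °C) to give 6.

Step 3. Incomplete scavenging of HOCl would lead to electrophilic chlorination of ring A at C5, and the doubly flanked aldehyde may oxidise slowly. Fallback, from 3 and returning at 7, bypassing 6: ring bromination (NBS, MeCN, 0 °C) should give 1-bromo-2,4-dimethoxy-3,6-dimethylbenzene F6. Bromine–lithium exchange (n-BuLi, THF, −78 °C) gives (2,4-dimethoxy-3,6-dimethylphenyl)lithium F7, which is quenched with CO2 and acidified to the acid 7.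

## Further compounds

F1 | step 5 | 4-formyl-3-hydroxy-2,5-dimethylphenyl 2,4-dimethoxy-3,6-dimethylbenzoate | COc1cc(C)c(C(=O)Oc2cc(C)c(C=O)c(O)c2C)c(OC)c1C
F2 | step 4 | 3-(benzyloxy)-2,5-dimethylphenol | Cc1cc(O)c(C)c(OCc2ccccc2)c1
F3 | step 4 | 3-(benzyloxy)-2,5-dimethylphenyl 2,4-dimethoxy-3,6-dimethylbenzoate | COc1cc(C)c(C(=O)Oc2cc(C)cc(OCc3ccccc3)c2C)c(OC)c1C
F4 | step 2 | N-[(2,4-dihydroxy-3,6-dimethylphenyl)methylidene]-N-methylmethanaminium chloride | Cc1cc(O)c(C)c(O)c1C=[N+](C)C.[Cl-]
F5 | step 2 | 2,4-dihydroxy-3,6-dimethylbenzaldehyde | Cc1cc(O)c(C)c(O)c1C=O
F6 | step 3 | 1-bromo-2,4-dimethoxy-3,6-dimethylbenzene | COc1cc(C)c(Br)c(OC)c1C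
F7 | step 3 | (2,4-dimethoxy-3,6-dimethylphenyl)lithium | [Li]c1c(C)cc(OC)c(C)c1OC
A1 | alternative 1 | benzyl 2-(benzyloxy)-4-[(2,4-dihydroxy-3,6-dimethylbenzoyl)oxy]-3,6-dimethylbenzoate | Cc1cc(O)c(C)c(O)c1C(=O)Oc1cc(C)c(C(=O)OCc2ccccc2)c(OCc3ccccc3)c1C
A2 | alternative 1 | benzyl 2-(benzyloxy)-3,6-dimethyl-4-[(4-methyl-3,5,7-trioxooctanoyl)oxy]benzoate | CC(=O)CC(=O)C(C)C(=O)CC(=O)Oc1cc(C)c(C(=O)OCc2ccccc2)c(OCc3ccccc3)c1C
A3 | alternative 1 | benzyl 2-(benzyloxy)-4-hydroxy-3,6-dimethylbenzoate | Cc1cc(O)c(C)c(OCc2ccccc2)c1C(=O)OCc1ccccc1
A4 | alternative 2 | benzyl 2-(benzyloxy)-4-[(2,4-dimethoxy-3,6-dimethylbenzoyl)oxy]-3,6-dimethylbenzoate | COc1cc(C)c(C(=O)Oc2cc(C)c(C(=O)OCc3ccccc3)c(OCc4ccccc4)c2C)c(OC)c1C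
A5 | alternative 2 | [3-(benzyloxy)-4-(benzyloxycarbonyl)-2,5-dimethylphenyl](2,4,6-trimethoxyphenyl)iodonium tosylate | COc1cc(OC)c([I+]c2cc(C)c(C(=O)OCc3ccccc3)c(OCc3ccccc3)c2C)c(OC)c1.Cc1ccc(S(=O)(=O)[O-])cc1
A6 | alternative 2 | potassium 2,4-dimethoxy-3,6-dimethylbenzoate | COc1cc(C)c(C(=O)[O-])c(OC)c1C.[K+]
A7 | alternative 3 | benzyl 4-[(2,4-dimethoxy-3,6-dimethylbenzoyl)oxy]-2-hydroxy-3,6-dimethylbenzoate | COc1cc(C)c(C(=O)Oc2cc(C)c(C(=O)OCc3ccccc3)c(O)c2C)c(OC)c1C
A8 | alternative 3 | 3-methyl-4,4-bis[(trimethylsilyl)oxy]buta-1,3-dien-2-yl 2,4-dimethoxy-3,6-dimethylbenzoate | C=C(OC(=O)c1c(C)cc(OC)c(C)c1OC)C(C)=C(O[Si](C)(C)C)O[Si](C)(C)C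
A9 | alternative 3 | benzyl but-2-ynoate | CC#CC(=O)OCc1ccccc1
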